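## Structural features

The target is a monocyclic cembranoid: one 14-membered carbocycle, numbered here with cembrane locants (ring C1–C14; C1 carries the isopropenyl group C15(=C16H2)C17H3; C18 is the acetoxymethyl carbon on C4, C19 the exocyclic methylene on C8, C20 the methyl on C12). It has three stereocentres: C1 (R) and C2 (S, acetoxy) are adjacent and anti, while C7 (R, free OH) is 1,6 to C2 and has no neighbour that could relay its configuration. Three alkenes lie in or on the ring: C3=C4, in which the ring carbons C2 and C5 are cis (it is E by CIP only because C18 bears oxygen), C8=C19 next to the C7 carbinol, and C11=C12 (E). Fragile groups are the two allylic acetates (C2, C18), which ionise with Pd(0) or acid, the free allylic alcohol, and the 3-oxy-1,5-diene C16=C15–C1–C2(O)–C3=C4, which is prone to oxy-Cope rearrangement as a hot alkoxide. The real difficulty is to close the 14-membered ring while fixing the C1/C2 pair and the ring-cis trisubstituted C3=C4, and to finish with three allylic oxygens of which only O7 is free. The feature the key step exploits is the unit C2(O)–C1(H)–C15(=C16), the homoallylic-alcohol retron of a [2,3]-Wittig shift. If C3=C4 is written as C3≡C4, C2–H becomes the one acidic C–H, so the C1–C2 bond, both adjacent stereocentres, the isopropenyl group and the 14-ring can all come from a 17-membered cyclic ether C2–O–C16; syn addition to the resulting cycloalkyne then gives the ring-cis C3=C4. In addition, C19, C8–C14, C20, C1 and C15–C17 (13 of 20 carbons, including the E C11=C12 bond) are the skeleton of geranylacetone.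

## Logic of the disconnections

21 ⇒ 20 ⇒ 19. The O–Si bond at C7 is restored and the two O–acetyl bonds at C2 and C18 are cut. Only O7 is free in 21, so C7 must carry the one group that outlasts the acetylation. The gain is that the two hydroxyls of 19 are treated alike and no selective acylation is needed. The demand is that the silyl group is removed without cleaving or shifting allylic acetates.

19 ⇒ 18 ⇒ 16. C4–C18 is cut, then C4–I and C3–H. A ring-cis C3=C4 with C18 trans to C2 is exactly what syn addition of H (to C3) and a carbon group (to C4) across a cycloalkyne gives. The gain is loss of the trisubstituted alkene and one carbon. The demands are metal at C4 and not C3, retention in both replacements, and no Pd(0) once allylic acetates exist.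

16 ⇒ 14 (key). C1–C2 is cut and the oxygen on C2 is joined to C16 (retro-[2,3]-Wittig). Two adjacent stereocentres, the isopropenyl group and the carbocycle disappear together; 14 has one stereocentre and an ether link. The forward step must deprotonate at C2 only, shift [2,3] and not [1,2], give the anti pair, and select one face.

14 ⇒ 13 ⇒ 12. O–Si is cut, then C7–C8. C7(OH)–C8(=C19H2) is the retron of an alkenyl-metal addition to an aldehyde, and the alkenyl triflate comes from a methyl ketone. The gain is an open chain without any stereocentre, closed to a 17-ring that is less strained than a 14-ring. The demands are catalyst control of the aldehyde face and high dilution.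

12 ⇒ 11 ⇒ 9. Functional-group changes only: the C7 aldehyde from a dioxolane, and the C8–O–S bond of the triflate from the methyl ketone. The demands are methyl-side (kinetic) enolisation and an acid hydrolysis that spares the triflate.

9 ⇒ 4 + 7. O–C16 is cut. This ether is the tether of the key step and is made by plain O-alkylation. The gain is two pieces of 8 and 13 carbons. The demands are SN2 (not SN2′) at C16 and no enolisation of the ketone.

7 ⇒ 6 ⇒ 5. C16–Br and C16–O are cut back to the C16–H of 5, which supplies 13 carbons and the E C11=C12 bond. The demand is oxidation at the terminal (E)-methyl group only.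

4 ⇒ 1 + 2. C4–C5 is cut (acetylide alkylation). The demand is C- and not O-alkylation of the dianion.

## Other disconnections considered

Alternative 1: (the first that comes to mind) cut C1–C2 in the 14-ring itself. The forward key step would be an intramolecular chromium(II)-mediated allylation (Nozaki–Hiyama) of the open-chain (E)-allylic bromide–enal A1, giving the macrocyclic homoallylic alcohol A2 and, after acetylation, 20. A1 needs the ring-cis, C18-oxygenated trisubstituted enal to be built stereoselectively on an open chain together with C7 and its protecting group, which is estimated at several steps more than ether 9. In the 14-membered chromium transition state nothing but the remote C7 centre distinguishes the aldehyde faces, so both anti products are expected unless a chiral ligand overrides the ring. The enal is also a 1,4-acceptor. The chosen plan makes the same bond through a five-membered transition state inside a ring that already exists.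

Alternative 2: cut C3=C4 and add a temporary lactone ring between O7 and C18. The forward key step would be an intramolecular Horner–Wadsworth–Emmons reaction of the aldehyde–phosphonolactone A3 to the bridged (E)-alkylidene lactone A4, whose lactone is later reduced to C18–OH and C7–OH. This step sets no stereocentre, so C1/C2 need a separate intermolecular reagent-controlled allylation and C2 its own protecting group. The C3 aldehyde is α-oxygenated and can epimerise at C2 under the basic olefination. The bridge does not enforce E over Z, since both alkylidene isomers fit a 14-ring. Opening the bridge frees O7 and O18 together, so telling three hydroxyls apart would take about six closing steps against three here.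

Alternative 3: cut C3≡C4 of 16. The forward key step would be ring-closing alkyne metathesis (molybdenum alkylidyne) of diyne A5 (C2–OH shown free; it would have to be masked), giving 16 directly. All three stereocentres would have to be set on the open chain by separate reagent-controlled reactions, the C1/C2 pair again by an intermolecular allylation. A propargylic oxygen next to the reacting alkyne slows alkylidyne catalysts and needs a protecting group distinct from that on O7, and two methyl-capped alkynes must be installed. The plan is estimated three to four steps longer and uses the alkyne only for ring closure, whereas in the chosen plan the same alkyne also activates C2–H for the key step.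

Key step: step 9

Remark 1: (E)-geranylacetone 5 is taken to be bought as the single E isomer; a commercial E/Z mixture would have to be separated first.
Remark 2: the sense of induction of the chiral ligand in step 7 is assigned by analogy only; its antipode is equally available and would be used if the sense is the reverse. Both enantiomers of the lithium amide are available, and the one that gives 16 is used in step 9.

## Route

Step 1
Reactants: 1 prop-2-yn-1-ol; 2 2-(2-bromoethyl)-1,3-dioxolane
Product: 4 5-(1,3-dioxolan-2-yl)pent-2-yn-1-ol, via dilithiated propargyl alcohol 3 (not isolated)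
Conditions: n-BuLi (2.1 equiv), THF/DMPU, −78 → −20 °C; then 2, −20 °C → rt; then H2O
Reagents that add atoms: none
Why: Alkylation of the O,C-dianion of propargyl alcohol: in THF/DMPU the acetylide carbon is far more nucleophilic than the alkoxide, so the primary bromide is displaced at carbon (SN2) to give the C2–C7 unit with C7 masked as a dioxolane; no stereocentre is formed.

Step 2
Reactants: 5 (E)-geranylacetone
Product: 6 (5E,9E)-11-hydroxy-6,10-dimethylundeca-5,9-dien-2-one
Conditions: SeO2 (0.1 equiv), salicylic acid (0.1 equiv), t-BuOOH (3 equiv), CH2Cl2, 0 °C → rt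
Reagents that add atoms: tert-butyl hydroperoxide, CC(C)(C)OO (source of the oxygen, passed on through catalytic SeO2)
Why: SeO2/t-BuOOH allylic oxidation (ene reaction, then [2,3]-shift of the allylseleninic acid) attacks the terminal isopropylidene group at its (E)-methyl, as is usual for polyprenyl chains, and gives the (E)-allylic alcohol at C16; the ketone is inert at room temperature.

Step 3
Reactants: 6 (5E,9E)-11-hydroxy-6,10-dimethylundeca-5,9-dien-2-one
Product: 7 (5E,9E)-11-bromo-6,10-dimethylundeca-5,9-dien-2-one
Conditions: CBr4, PPh3, CH2Cl2, 0 °C
Reagents that add atoms: carbon tetrabromide, BrC(Br)(Br)Br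
Why: Appel bromination replaces the primary allylic hydroxyl by bromide through SN2 at C16 under neutral conditions, which spares the ketone and keeps the C1=C15 geometry.

Step 4
Reactants: 4 5-(1,3-dioxolan-2-yl)pent-2-yn-1-ol; 7 (5E,9E)-11-bromo-6,10-dimethylundeca-5,9-dien-2-one
Product: 9 (5E,9E)-11-{[5-(1,3-dioxolan-2-yl)pent-2-yn-1-yl]oxy}-6,10-dimethylundeca-5,9-dien-2-one, via sodium alkoxide 8 (not isolated)
Conditions: NaH (1.0 equiv relative to 4), THF, 0 °C; then 7, Bu4NI (cat.), 0 °C → rt
Reagents that add atoms: none
Why: Williamson ether synthesis: the propargylic alkoxide (a weak base, alcohol pKa about 13–14) displaces the primary allylic bromide by SN2 faster than it enolises the methyl ketone; the C2–O–C16 bond made here is the tether that the key step contracts.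

Step 5
Reactants: 9 keto ether (name as in step 4)
Product: 11 (5E,9E)-11-{[5-(1,3-dioxolan-2-yl)pent-2-yn-1-yl]oxy}-6,10-dimethylundeca-1,5,9-trien-2-yl trifluoromethanesulfonate, via potassium enolate 10 (not isolated)
Conditions: KHMDS (1.05 equiv), THF, −78 °C; then PhNTf2, −78 → 0 °C; aq. NH4Cl
Reagents that add atoms: N-phenylbis(trifluoromethanesulfonimide), O=S(=O)(N(c1ccccc1)S(=O)(=O)C(F)(F)F)C(F)(F)F
Why: Kinetic deprotonation by the hindered amide at −78 °C occurs on the methyl side (C19), and O-sulfonylation of the terminal enolate gives the 2-triflyloxy-1-alkene that carries the future exocyclic C8=C19; the propargylic ether C–H is far less acidic than the ketone and is untouched by one equivalent of KHMDS.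

Step 6
Reactants: 11 alkenyl triflate acetal (name as in step 5)
Product: 12 (5E,9E)-6,10-dimethyl-11-[(6-oxohex-2-yn-1-yl)oxy]undeca-1,5,9-trien-2-yl trifluoromethanesulfonate
Conditions: 2 M aq. HCl, THF, rt
Reagents that add atoms: water, O
Why: Acid-catalysed hydrolysis of the dioxolane releases the C7 aldehyde; the alkenyl triflate, the allyl propargyl ether and the trisubstituted alkenes are stable to dilute aqueous acid at room temperature.

Step 7
Reactants: 12 alkenyl triflate aldehyde (name as in step 6)
Product: 13 (3E,7E,12R)-3,7-dimethyl-11-methylidene-1-oxacycloheptadeca-3,7-dien-15-yn-12-ol (17-membered ether; cembrane locants: O bridges C2 and C16; 7R-OH; C8=C19H2)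
Conditions: CrCl2 (4 equiv), NiCl2 (2 mol %), (S)-N-[2-(4-isopropyl-4,5-dihydrooxazol-2-yl)-6-methylphenyl]methanesulfonamide (4.4 equiv), Et3N, THF, rt, slow addition of 12 (final about 2 mM); aqueous work-up
Reagents that add atoms: none
Why: Intramolecular Nozaki–Hiyama–Kishi reaction: Ni(0) inserts into the C8–OTf bond, the alkenyl group passes to chromium and adds chemoselectively to the aldehyde, forming C7–C8, the exocyclic methylene and the C7 carbinol at once and closing an unstrained 17-membered ring under high dilution; the 7R configuration is set by the chiral oxazoline–sulfonamide ligand on chromium (reagent control).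

Step 8
Reactants: 13 17-membered ether alcohol (name as in step 7)
Product: 14 tert-butyldimethylsilyl ether of 13 (7R)
Conditions: TBSCl, imidazole, DMF, rt
Reagents that add atoms: tert-butyldimethylsilyl chloride, CC(C)(C)[Si](C)(C)Cl
Why: Standard silylation of the secondary allylic alcohol; the TBS ether withstands the lithium amide, the zirconium and palladium steps and the acetylation, and is the last group removed, which is how O7 ends as the only free hydroxyl.

Step 9
Reactants: 14 TBS-protected 17-membered propargyl allyl ether (7R)
Product: 16 (1R,2R,7R,11E)-7-(tert-butyldimethylsilyloxy)-18-norcembra-8(19),11,15-trien-3-yn-2-ol (14-membered carbocycle; C1 isopropenyl; C2 OH; C3≡C4), via C2-lithiated ether 15 (not isolated)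
Conditions: C2-symmetric bis(1-phenylethyl)amine (whichever enantiomer leads to the 1R,2R alcohol), n-BuLi, THF, −78 → −25 °C; then H2O
Reagents that add atoms: none
Why: The lithium amide removes the propargylic C2–H (α to oxygen and to C3≡C4, the most acidic C–H of 14) to give the α-oxy propargyl-lithium 15, which undergoes a concerted suprafacial [2,3]-Wittig shift through a five-membered envelope transition state (C2, O, C16, C15, C1): C1–C2 forms, O–C16 breaks and the alkene moves to C15=C16, i.e. the isopropenyl group. The closest known reaction type is the [2,3]-Wittig ring contraction of macrocyclic propargyl allyl ethers to carbocyclic propargylic alcohols. The 14-membered carbocycle is closed by contraction of the 17-membered oxacycle (O, C16 and C15 leave the ring), so the ring-forming event is a five-centre sigmatropic shift between termini already held in one ring and not an end-to-end cyclisation. C1 is set relative to C2 by the (E) geometry of C1=C15 together with the exo position of the alkynyl group on the envelope, which gives the anti pair (C14 on C1 anti to O on C2, as in the target; the descriptor at C2 is R here only because the alkyne outranks C1). The absolute sense at C2 is set by the chiral amide, which distinguishes the two propargylic hydrogens (diastereotopic here because of C7); C7 is untouched and makes the unwanted anti isomer a diastereomer that can be removed by chromatography. The step needs deprotonation at C2 and not at the allylic C16–H (secured by the alkyne), a [2,3] and not a [1,2] shift (low temperature) and a base-stable group on O7 (the TBS ether); the lithium alkoxide is quenched cold so that no oxy-Cope reaction of the 3-oxido-1,5-enyne can follow.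

Step 10
Reactants: 16 14-membered propargylic alcohol (1R,2R,7R)
Product: 18 (1R,2R,3E,7R,11E)-4-iodo-7-(tert-butyldimethylsilyloxy)-18-norcembra-3,8(19),11,15-tetraen-2-ol (C2 and C5 cis on C3=C4), via C4-alkenylzirconocene 17 (not isolated)
Conditions: Cp2Zr(H)Cl (2.5 equiv), THF, rt; then I2, 0 °C; aq. Na2S2O3
Reagents that add atoms: iodine, II
Why: Hydrozirconation: the first equivalent forms the C2 zirconium alkoxide (H2 is lost) and the next adds Zr–H syn across C3≡C4 with zirconium at C4, the alkyne carbon remote from the branched, O-metalated C2 (steric control, as for 2-alkyn-1-ols). Iodinolysis of C–Zr goes with retention, and syn addition to a cycloalkyne can only give the ring-cis alkene, so C2 and C5 are cis and iodine is trans to C2; the internal alkyne reacts faster than the 1,1-disubstituted alkenes.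

Step 11
Reactants: 18 alkenyl iodide (1R,2R,3E,7R)
Product: 19 (1R,2S,3E,7R,11E)-7-(tert-butyldimethylsilyloxy)cembra-3,8(19),11,15-tetraene-2,18-diol
Conditions: Bu3SnCH2OH (1.5 equiv), Pd(PPh3)4 (10 mol %), 1,4-dioxane, 90 °C
Reagents that add atoms: (tributylstannyl)methanol, CCCC[Sn](CCCC)(CCCC)CO
Why: Stille coupling transfers the hydroxymethyl group to C4 with retention of alkene geometry, which puts C18 trans to C2 as in the target; it is run before any allylic acetate exists, so Pd(0) meets no ionisable allylic ester, and the free hydroxyls and silyl ether are tolerated.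

Step 12
Reactants: 19 C2,C18-diol (1R,2S,3E,7R)
Product: 20 (1R,2S,3E,7R,11E)-7-(tert-butyldimethylsilyloxy)cembra-3,8(19),11,15-tetraene-2,18-diyl diacetate
Conditions: Ac2O, pyridine, DMAP (cat.), CH2Cl2, 0 °C → rt
Reagents that add atoms: acetic anhydride, CC(=O)OC(C)=O
Why: DMAP-catalysed acetylation esterifies the only two free hydroxyls (C2 secondary allylic, C18 primary allylic) in one operation; no stereocentre is touched.

Step 13
Reactants: 20 silyl ether diacetate
Product: 21 (1R,2S,3E,7R,11E)-7-hydroxycembra-3,8(19),11,15-tetraene-2,18-diyl diacetate (target, CNP0077636.1)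
Conditions: HF·pyridine, pyridine/THF, 0 °C → rt
Reagents that add atoms: none
Why: Fluoride cleavage of the Si–O bond with buffered HF·pyridine releases the C7 alcohol; the medium is not basic enough to cleave or shift the acetates and not acidic enough to ionise the allylic esters.

## Compound list

1 | prop-2-yn-1-ol (propargyl alcohol) | OCC#C | starting material
2 | 2-(2-bromoethyl)-1,3-dioxolane | BrCCC1OCCO1 | starting material
3 | O,C-dilithiated prop-2-yn-1-ol (not isolated) | [Li]OCC#C[Li] | intermediate
4 | 5-(1,3-dioxolan-2-yl)pent-2-yn-1-ol (C2–C7 unit) | OCC#CCCC1OCCO1 | intermediate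
5 | (E)-geranylacetone, (5E)-6,10-dimethylundeca-5,9-dien-2-one | CC(=O)CC/C=C(\C)CCC=C(C)C | starting material
6 | (5E,9E)-11-hydroxy-6,10-dimethylundeca-5,9-dien-2-one | CC(=O)CC/C=C(\C)CC/C=C(\C)CO | intermediate
7 | (5E,9E)-11-bromo-6,10-dimethylundeca-5,9-dien-2-one | CC(=O)CC/C=C(\C)CC/C=C(\C)CBr | intermediate
8 | sodium 5-(1,3-dioxolan-2-yl)pent-2-yn-1-olate (not isolated) | [Na+].[O-]CC#CCCC1OCCO1 | intermediate
9 | (5E,9E)-11-{[5-(1,3-dioxolan-2-yl)pent-2-yn-1-yl]oxy}-6,10-dimethylundeca-5,9-dien-2-one | CC(=O)CC/C=C(\C)CC/C=C(\C)COCC#CCCC1OCCO1 | intermediate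
10 | potassium enolate of 9, terminal (C8–O, C8=C19) (not isolated) | [K+].[O-]C(=C)CC/C=C(\C)CC/C=C(\C)COCC#CCCC1OCCO1 | intermediate
11 | (5E,9E)-11-{[5-(1,3-dioxolan-2-yl)pent-2-yn-1-yl]oxy}-6,10-dimethylundeca-1,5,9-trien-2-yl trifluoromethanesulfonate | C=C(OS(=O)(=O)C(F)(F)F)CC/C=C(\C)CC/C=C(\C)COCC#CCCC1OCCO1 | intermediate
12 | (5E,9E)-6,10-dimethyl-11-[(6-oxohex-2-yn-1-yl)oxy]undeca-1,5,9-trien-2-yl trifluoromethanesulfonate | C=C(OS(=O)(=O)C(F)(F)F)CC/C=C(\C)CC/C=C(\C)COCC#CCCC=O | intermediate
13 | (3E,7E,12R)-3,7-dimethyl-11-methylidene-1-oxacycloheptadeca-3,7-dien-15-yn-12-ol (17-membered ether, O between C2 and C16, 7R-OH) | C=C1CC/C=C(\C)CC/C=C(\C)COCC#CCC[C@H]1O | intermediate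
14 | tert-butyldimethylsilyl ether of 13 (7R) | C=C1CC/C=C(\C)CC/C=C(\C)COCC#CCC[C@H]1O[Si](C)(C)C(C)(C)C | intermediate
15 | C2-lithiated 14, α-oxy propargyl-lithium (not isolated) | C=C1CC/C=C(\C)CC/C=C(\C)COC([Li])C#CCC[C@H]1O[Si](C)(C)C(C)(C)C | intermediate
16 | (1R,2R,7R,11E)-7-(tert-butyldimethylsilyloxy)-18-norcembra-8(19),11,15-trien-3-yn-2-ol | C=C1CC/C=C(\C)CC[C@H](C(=C)C)[C@@H](O)C#CCC[C@H]1O[Si](C)(C)C(C)(C)C | intermediate
17 | C4-(chlorozirconocenyl) alkene with C2–O–Zr(Cl)Cp2, from syn Zr–H addition to 16 (not isolated; Cp drawn σ-bonded) | C=C1CC/C=C(\C)CC[C@H](C(=C)C)[C@@H](O[Zr](Cl)(C2C=CC=C2)C2C=CC=C2)/C=C(/[Zr](Cl)(C2C=CC=C2)C2C=CC=C2)CC[C@H]1O[Si](C)(C)C(C)(C)C | intermediate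
18 | (1R,2R,3E,7R,11E)-4-iodo-7-(tert-butyldimethylsilyloxy)-18-norcembra-3,8(19),11,15-tetraen-2-ol | C=C1CC/C=C(\C)CC[C@H](C(=C)C)[C@@H](O)/C=C(/I)CC[C@H]1O[Si](C)(C)C(C)(C)C | intermediate
19 | (1R,2S,3E,7R,11E)-7-(tert-butyldimethylsilyloxy)cembra-3,8(19),11,15-tetraene-2,18-diol | C=C1CC/C=C(\C)CC[C@H](C(=C)C)[C@@H](O)/C=C(/CO)CC[C@H]1O[Si](C)(C)C(C)(C)C | intermediate
20 | (1R,2S,3E,7R,11E)-7-(tert-butyldimethylsilyloxy)cembra-3,8(19),11,15-tetraene-2,18-diyl diacetate | C=C1CC/C=C(\C)CC[C@H](C(=C)C)[C@@H](OC(C)=O)/C=C(/COC(C)=O)CC[C@H]1O[Si](C)(C)C(C)(C)C | intermediate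
21 | (1R,2S,3E,7R,11E)-7-hydroxycembra-3,8(19),11,15-tetraene-2,18-diyl diacetate | C=C1CC/C=C(\C)CC[C@H](C(=C)C)[C@@H](OC(C)=O)/C=C(/COC(C)=O)CC[C@H]1O | target

## Step count and least certain steps

Total: 13 steps. Longest linear sequence: 12 steps (steps 2–13, from 5); step 1 is the only step off the main line.

Step 9 (key step). What may go wrong: deprotonation at the allylic C16–H or the propargylic C5–H in place of C2–H, a competing [1,2]-shift, or weak selection between the two diastereotopic C2 hydrogens (mismatched pairing of the amide with C7), which would give mainly the anti product of the opposite C1/C2 sense. Fallback, which makes C1–C2 by an intermolecular allylation and closes the 14-ring directly; it sets out from 4 and 7 and comes back at 16. Alcohol 4 would be oxidised (MnO2, CH2Cl2) to 5-(1,3-dioxolan-2-yl)pent-2-ynal F1. A chromium(II)-mediated Nozaki–Hiyama allylation of F1 with bromide 7 (CrCl2, chiral oxazoline–sulfonamide ligand, THF; anti through the cyclic transition state, face chosen by the ligand; the ketone is inert) should give the anti keto alcohol F2. PMB protection (4-methoxybenzyl trichloroacetimidate, cat. CSA) would give the PMB ether F3, and KHMDS/PhNTf2 the alkenyl triflate F4. Dilute aqueous acid would then give the aldehyde F5, and Ni/Cr ring closure at C7–C8 with the chiral ligand the 14-membered alcohol F6. TBSCl/imidazole would give the silyl ether F7, and DDQ (CH2Cl2/buffer) would remove the PMB group to give 16.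

Step 7. What may go wrong: oligomerisation in place of ring closure, or poor facial selectivity at the aldehyde so that both C7 epimers form. Fallback, which sets C7 by reduction in place of addition; it sets out from 13 (as the epimer mixture, also available with achiral NiCl2/CrCl2 in DMSO) and comes back at 13. Oxidation with DMP would give the 17-membered α-methylene ketone F8. Corey–Bakshi–Shibata reduction (methyl oxazaborolidine, BH3·SMe2, −40 °C), in which the 1,1-disubstituted alkenyl group acts as the large substituent, should return 13 as the 7R alcohol.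

Step 10. What may go wrong: Zr–H addition with the wrong regiochemistry (zirconium at C3), or competing hydrozirconation of the isopropenyl or C8 methylene groups. Fallback, which uses a hydroxyl-directed hydrosilylation; it sets out from 16 and comes back at 18. Platinum-catalysed syn hydrosilylation directed by the free propargylic hydroxyl (PtCl2/XPhos, Et3SiH, THF) should give the C4-triethylsilyl alkene F9, with silicon on the carbon remote from the carbinol. Iododesilylation (NIS, hexafluoroisopropanol, 0 °C, retention) would then give 18.

Step 11. What may go wrong: slow transmetalation of the sp3 stannane, so that protodeiodination or homocoupling takes over. Fallback, which brings C18 in as carbon monoxide; it sets out from 18 and comes back at 19. Palladium-catalysed methoxycarbonylation (CO 1 atm, Pd(OAc)2/dppf, Et3N, MeOH/DMF) should give the methyl ester F10 with retention; C2–OH is trans to the ester and cannot lactonise. Reduction with DIBAL-H (CH2Cl2, −78 °C) would give 19.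

## Further compounds

F1 | step 9 | 5-(1,3-dioxolan-2-yl)pent-2-ynal | O=CC#CCCC1OCCO1
F2 | step 9 | anti keto alcohol: C19H3–C8(=O) chain, (1R,2R) C1 isopropenyl/C2 OH, C3≡C4, C7 dioxolane (cembrane locants) | CC(=O)CC/C=C(\C)CC[C@H](C(=C)C)[C@@H](O)C#CCCC1OCCO1
F3 | step 9 | 4-methoxybenzyl ether of F2 | CC(=O)CC/C=C(\C)CC[C@H](C(=C)C)[C@@H](OCc1ccc(OC)cc1)C#CCCC1OCCO1
F4 | step 9 | terminal alkenyl triflate (C8–OTf, C8=C19) of F3 | C=C(OS(=O)(=O)C(F)(F)F)CC/C=C(\C)CC[C@H](C(=C)C)[C@@H](OCc1ccc(OC)cc1)C#CCCC1OCCO1
F5 | step 9 | C7 aldehyde from F4 | C=C(OS(=O)(=O)C(F)(F)F)CC/C=C(\C)CC[C@H](C(=C)C)[C@@H](OCc1ccc(OC)cc1)C#CCCC=O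
F6 | step 9 | 14-membered (7R)-alcohol with C2–OPMB and C3≡C4 | C=C1CC/C=C(\C)CC[C@H](C(=C)C)[C@@H](OCc2ccc(OC)cc2)C#CCC[C@H]1O
F7 | step 9 | tert-butyldimethylsilyl ether of F6 | C=C1CC/C=C(\C)CC[C@H](C(=C)C)[C@@H](OCc2ccc(OC)cc2)C#CCC[C@H]1O[Si](C)(C)C(C)(C)C
F8 | step 7 | 17-membered α-methylene ketone (C7=O, C8=C19H2) | C=C1CC/C=C(\C)CC/C=C(\C)COCC#CCCC1=O
F9 | step 10 | C4-triethylsilyl alkene from syn hydrosilylation of 16 | C=C1CC/C=C(\C)CC[C@H](C(=C)C)[C@@H](O)/C=C(/[Si](CC)(CC)CC)CC[C@H]1O[Si](C)(C)C(C)(C)C
F10 | step 11 | C18 methyl ester (C2–OH free, C7–OTBS) | C=C1CC/C=C(\C)CC[C@H](C(=C)C)[C@@H](O)/C=C(/C(=O)OC)CC[C@H]1O[Si](C)(C)C(C)(C)C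
A1 | alternative 1 | open-chain (E)-allylic bromide–enal (C16–Br; C2 aldehyde; C18–OAc; 7R-OTBS) | O=C/C=C(/COC(C)=O)CC[C@@H](O[Si](C)(C)C(C)(C)C)C(=C)CC/C=C(\C)CC/C=C(\C)CBr
A2 | alternative 1 | macrocyclic alcohol from C1–C2 allylation (C2–OH, C18–OAc, C7–OTBS) | C=C1CC/C=C(\C)CC[C@H](C(=C)C)[C@@H](O)/C=C(/COC(C)=O)CC[C@H]1O[Si](C)(C)C(C)(C)C
A3 | alternative 2 | C3 aldehyde (C2–OPMB) tethered to an α-diethylphosphono-δ-lactone (O7–C18 lactone) | O=C[C@H](OCc1ccc(OC)cc1)[C@@H](C(=C)C)CC/C(C)=C/CCC(=C)[C@H]1CCC(P(=O)(OCC)OCC)C(=O)O1
A4 | alternative 2 | 14-membered ring bridged by the (E)-alkylidene δ-lactone (O7–C18) | C=C1CC/C=C(\C)CC[C@H](C(=C)C)[C@@H](OCc2ccc(OC)cc2)/C=C2\CC[C@H]1OC2=O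
A5 | alternative 3 | open-chain diyne with methyl-capped alkynes at C3 and C4 | CC#C[C@H](O)[C@@H](C(=C)C)CC/C(C)=C/CCC(=C)[C@H](O[Si](C)(C)C(C)(C)C)CCC#CC
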